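**Plan**

1. Numbering: chroman O1, C2–C4, C4a, C5–C8, C8a; side chain C1'–C12' counted from C2. After removal of a silyl group from the C6 oxygen, the retrosynthesis cuts C2'–C3' and, in the same operation, the C4'–CH3 bond.
2. The enabling feature is the (E)-C3'=C4' alkene with its C4' methyl trans to H–C3': this is the imprint of a syn methylmetalation of a terminal alkyne. The metalated carbon C3' is then joined to C2', a primary carbon next to unbranched C1', with ring oxygen O1 on C2 (γ to C2'), so an alkylpalladium at C2' has no β-heteroatom to expel.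
3. Three components result: a C13 dienyne, Me3Al and a 2-(2-iodoethyl)chroman. The dienyne is cut at C5'–C6' into (E)-geranyl bromide and a silyl-capped propargyl anion.
4. The iodide goes back to (S)-Trolox: the carboxyl carbon becomes C1', a Wittig methylene becomes C2' (cut C1'=C2'), then hydroboration–oxidation and iodination.
5. Forward, the benzene ring and the dihydropyran ring are present from the start; the chain is joined in one flask at step 9 and desilylation ends the route.
6. Stereochemistry: C2 comes with (S)-Trolox and is never touched (the descriptor becomes R in the target only through a change in CIP priorities). C3'=C4' (E) comes from syn carbometalation and stereoretentive coupling; C7'=C8' (E) comes from geranyl bromide.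

Key step: step 9

Remark: (S)-Trolox and (E)-geranyl bromide are assumed to be purchased enantiomerically and geometrically pure.

**Step 1**
Reactants: 1 (2E)-1-bromo-3,7-dimethylocta-2,6-diene (geranyl bromide); 2 trimethyl(prop-1-yn-1-yl)silane
Product: 4 trimethyl[(5E)-6,10-dimethylundeca-5,9-dien-1-yn-1-yl]silane, via [3-(trimethylsilyl)prop-2-yn-1-yl]lithium 3 (not isolated)
Conditions: n-BuLi, THF, −78 °C to −20 °C; then 1, −78 °C to rt
Reagents that add atoms: none
Why: Deprotonation of 2 at the propargylic methyl should give the silyl-capped propargyl anion 3, whose silyl group steers alkylation to the propargylic carbon, and SN2 displacement at the primary allylic bromide of 1 leaves the (E)-alkene untouched (propargylation of an allylic halide).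

**Step 2**
Reactants: 4 trimethyl[(5E)-6,10-dimethylundeca-5,9-dien-1-yn-1-yl]silane
Product: 5 (5E)-6,10-dimethylundeca-5,9-dien-1-yne
Conditions: K2CO3 (cat.), MeOH, rt
Reagents that add atoms: none
Why: Methoxide-mediated protodesilylation of the alkynylsilane should free the terminal alkyne without affecting the two trisubstituted alkenes.

**Step 3**
Reactants: 6 (2S)-6-hydroxy-2,5,7,8-tetramethyl-3,4-dihydro-2H-chromene-2-carboxylic acid ((S)-Trolox)
Product: 7 methyl (2S)-6-hydroxy-2,5,7,8-tetramethyl-3,4-dihydro-2H-chromene-2-carboxylate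
Conditions: MeOH, H2SO4 (cat.), reflux
Reagents that add atoms: methanol, CO
Why: Fischer esterification of the tertiary acid; C2 is quaternary and cannot racemise.

**Step 4**
Reactants: 7 methyl (2S)-6-hydroxy-2,5,7,8-tetramethyl-3,4-dihydro-2H-chromene-2-carboxylate
Product: 8 methyl (2S)-6-{[tert-butyl(dimethyl)silyl]oxy}-2,5,7,8-tetramethyl-3,4-dihydro-2H-chromene-2-carboxylate
Conditions: TBSCl, imidazole, DMF, 50 °C
Reagents that add atoms: tert-butyldimethylsilyl chloride, CC(C)(C)[Si](C)(C)Cl
Why: Silylation of the phenol (flanked by two methyl groups, hence gentle heating) masks the acidic and oxidation-prone O–H for the organometallic steps and can later be removed by fluoride in the presence of the triene.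

**Step 5**
Reactants: 8 methyl (2S)-6-{[tert-butyl(dimethyl)silyl]oxy}-2,5,7,8-tetramethyl-3,4-dihydro-2H-chromene-2-carboxylate
Product: 10 (2S)-6-{[tert-butyl(dimethyl)silyl]oxy}-2,5,7,8-tetramethyl-3,4-dihydro-2H-chromene-2-carbaldehyde, via aluminium hemiacetal 9 (not isolated)
Conditions: i-Bu2AlH (1.1 equiv), CH2Cl2, −78 °C; MeOH quench at −78 °C, aqueous work-up
Reagents that add atoms: none
Why: Partial reduction of the ester should stop at the aldehyde level because the tetrahedral aluminium hemiacetal 9, held by chelation to O1, survives at −78 °C until work-up; the aldehyde has no α-hydrogen, so C2 is safe.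

**Step 6**
Reactants: 10 (2S)-6-{[tert-butyl(dimethyl)silyl]oxy}-2,5,7,8-tetramethyl-3,4-dihydro-2H-chromene-2-carbaldehyde
Product: 11 tert-butyl{[(2S)-2-ethenyl-2,5,7,8-tetramethyl-3,4-dihydro-2H-chromen-6-yl]oxy}dimethylsilane
Conditions: Ph3PCH3Br, KOt-Bu, THF, 0 °C to rt
Reagents that add atoms: methyltriphenylphosphonium bromide, C[P+](c1ccccc1)(c1ccccc1)c1ccccc1.[Br-]
Why: Wittig methylenation of the non-enolisable aldehyde should install C2' as a terminal alkene while the quaternary C2 stays untouched.

**Step 7**
Reactants: 11 tert-butyl{[(2S)-2-ethenyl-2,5,7,8-tetramethyl-3,4-dihydro-2H-chromen-6-yl]oxy}dimethylsilane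
Product: 13 2-[(2S)-6-{[tert-butyl(dimethyl)silyl]oxy}-2,5,7,8-tetramethyl-3,4-dihydro-2H-chromen-2-yl]ethan-1-ol, via B-alkyl-9-BBN adduct 12 (not isolated)
Conditions: 9-BBN-H, THF, 0 °C to rt; then H2O2, aq NaOH, 0 °C
Reagents that add atoms: hydrogen peroxide, OO
Why: Anti-Markovnikov hydroboration with the bulky borane should place boron on terminal C2' (the neopentyl-like C1' is strongly disfavoured), and oxidation with retention gives the primary alcohol (hydroboration–oxidation).

**Step 8**
Reactants: 13 2-[(2S)-6-{[tert-butyl(dimethyl)silyl]oxy}-2,5,7,8-tetramethyl-3,4-dihydro-2H-chromen-2-yl]ethan-1-ol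
Product: 14 tert-butyl{[(2S)-2-(2-iodoethyl)-2,5,7,8-tetramethyl-3,4-dihydro-2H-chromen-6-yl]oxy}dimethylsilane
Conditions: I2, PPh3, imidazole, CH2Cl2, 0 °C to rt
Reagents that add atoms: iodine, II
Why: Appel-type iodination should convert the primary alcohol into the primary iodide by SN2 displacement of the alkoxyphosphonium under near-neutral conditions that the aryl silyl ether tolerates.

**Step 9**
Reactants: 5 (5E)-6,10-dimethylundeca-5,9-dien-1-yne; 14 tert-butyl{[(2S)-2-(2-iodoethyl)-2,5,7,8-tetramethyl-3,4-dihydro-2H-chromen-6-yl]oxy}dimethylsilane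
Product: 17 tert-butyldimethyl{[(2R)-2,5,7,8-tetramethyl-2-[(3E,7E)-4,8,12-trimethyltrideca-3,7,11-trien-1-yl]-3,4-dihydro-2H-chromen-6-yl]oxy}silane, via (E)-alkenyldimethylalane 15 (not isolated), via (E)-alkenylzinc chloride 16 (not isolated)
Conditions: 5 (1.5 equiv), Me3Al, Cp2ZrCl2 (0.25 equiv), CH2Cl2, 0 °C to rt; volatiles removed in vacuo; ZnCl2, THF, 0 °C; then 14, Pd2(dba)3 (2 mol %), PCyp3 (8 mol %), N-methylimidazole, THF/NMP, 80 °C
Reagents that add atoms: trimethylaluminium, C[Al](C)C
Why: Cp2ZrCl2 and Me3Al form a Zr/Al methylmetal species that adds methyl and metal syn across the terminal alkyne of 5, methyl to the internal carbon (future C4') and aluminium to the terminal carbon (future C3'), giving (E)-alkenylalane 15, which exchanges with ZnCl2 to alkenylzinc chloride 16; zerovalent palladium carrying electron-rich PCyp3 then inserts into the primary C2'–I bond of 14, takes the alkenyl group from zinc and reductively eliminates to form the C2'–C3' bond with retention of alkene geometry. The closest known reaction types are the Negishi zirconium-catalysed methylalumination of terminal alkynes with in-flask aluminium-to-zinc exchange, and the palladium/trialkylphosphine Negishi coupling of alkenylzinc halides with primary alkyl iodides that carry β-hydrogens. No ring is closed and no stereocentre is made: the only stereochemical element created is the C3'=C4' double bond, whose (E) geometry follows from syn carbometalation (methyl and metal cis) and stereoretentive transmetalation and reductive elimination, while the quaternary C2 lies two bonds from the reacting carbon, bears no hydrogen and cannot epimerise. The step needs three selectivities: addition to the alkyne in the presence of two trisubstituted alkenes (these are inert to the Zr/Al reagent at room temperature, and the terminal alkyne takes methyl at its substituted carbon); alkenyl rather than methyl transfer (vinylic groups leave aluminium and zinc faster than methyl, and surplus Me3Al is pumped off before the exchange); and coupling rather than β-hydride elimination (fast transmetalation at the bulky phosphine complex, C2' is primary, C1' is unbranched, and O1 sits on C2, γ to palladium, so no β-alkoxide elimination can open the dihydropyran ring).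

**Step 10**
Reactants: 17 tert-butyldimethyl{[(2R)-2,5,7,8-tetramethyl-2-[(3E,7E)-4,8,12-trimethyltrideca-3,7,11-trien-1-yl]-3,4-dihydro-2H-chromen-6-yl]oxy}silane
Product: 18 (2R)-2,5,7,8-tetramethyl-2-[(3E,7E)-4,8,12-trimethyltrideca-3,7,11-trien-1-yl]-3,4-dihydro-2H-chromen-6-ol
Conditions: Bu4NF, AcOH, THF, 0 °C to rt, under argon
Reagents that add atoms: none
Why: Fluoride should cleave the aryl O–Si bond (silyl ether deprotection), the acetic acid buffer delivers the phenol directly instead of the air-sensitive phenoxide, and neither the alkenes nor C2 is affected.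

**Compound list**

1 | (2E)-1-bromo-3,7-dimethylocta-2,6-diene (geranyl bromide) | BrC/C=C(\C)CCC=C(C)C | starting material
2 | trimethyl(prop-1-yn-1-yl)silane | CC#C[Si](C)(C)C | starting material
3 | [3-(trimethylsilyl)prop-2-yn-1-yl]lithium | [Li]CC#C[Si](C)(C)C | intermediate
4 | trimethyl[(5E)-6,10-dimethylundeca-5,9-dien-1-yn-1-yl]silane | C[Si](C)(C)C#CCC/C=C(\C)CCC=C(C)C | intermediate
5 | (5E)-6,10-dimethylundeca-5,9-dien-1-yne | C#CCC/C=C(\C)CCC=C(C)C | intermediate
6 | (2S)-6-hydroxy-2,5,7,8-tetramethyl-3,4-dihydro-2H-chromene-2-carboxylic acid ((S)-Trolox) | OC(=O)[C@]1(C)CCc2c(C)c(O)c(C)c(C)c2O1 | starting material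
7 | methyl (2S)-6-hydroxy-2,5,7,8-tetramethyl-3,4-dihydro-2H-chromene-2-carboxylate | COC(=O)[C@]1(C)CCc2c(C)c(O)c(C)c(C)c2O1 | intermediate
8 | methyl (2S)-6-{[tert-butyl(dimethyl)silyl]oxy}-2,5,7,8-tetramethyl-3,4-dihydro-2H-chromene-2-carboxylate | COC(=O)[C@]1(C)CCc2c(C)c(O[Si](C)(C)C(C)(C)C)c(C)c(C)c2O1 | intermediate
9 | bis(2-methylpropyl)aluminium [(2S)-6-{[tert-butyl(dimethyl)silyl]oxy}-2,5,7,8-tetramethyl-3,4-dihydro-2H-chromen-2-yl](methoxy)methanolate (both epimers at the hemiacetal carbon) | COC(O[Al](CC(C)C)CC(C)C)[C@]1(C)CCc2c(C)c(O[Si](C)(C)C(C)(C)C)c(C)c(C)c2O1 | intermediate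
10 | (2S)-6-{[tert-butyl(dimethyl)silyl]oxy}-2,5,7,8-tetramethyl-3,4-dihydro-2H-chromene-2-carbaldehyde | O=C[C@]1(C)CCc2c(C)c(O[Si](C)(C)C(C)(C)C)c(C)c(C)c2O1 | intermediate
11 | tert-butyl{[(2S)-2-ethenyl-2,5,7,8-tetramethyl-3,4-dihydro-2H-chromen-6-yl]oxy}dimethylsilane | C=C[C@]1(C)CCc2c(C)c(O[Si](C)(C)C(C)(C)C)c(C)c(C)c2O1 | intermediate
12 | 9-{2-[(2R)-6-{[tert-butyl(dimethyl)silyl]oxy}-2,5,7,8-tetramethyl-3,4-dihydro-2H-chromen-2-yl]ethyl}-9-borabicyclo[3.3.1]nonane (same spatial arrangement at C2 as 11; descriptor R by CIP priority) | C(C[C@]1(C)CCc2c(C)c(O[Si](C)(C)C(C)(C)C)c(C)c(C)c2O1)B1C2CCCC1CCC2 | intermediate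
13 | 2-[(2S)-6-{[tert-butyl(dimethyl)silyl]oxy}-2,5,7,8-tetramethyl-3,4-dihydro-2H-chromen-2-yl]ethan-1-ol | OCC[C@]1(C)CCc2c(C)c(O[Si](C)(C)C(C)(C)C)c(C)c(C)c2O1 | intermediate
14 | tert-butyl{[(2S)-2-(2-iodoethyl)-2,5,7,8-tetramethyl-3,4-dihydro-2H-chromen-6-yl]oxy}dimethylsilane | ICC[C@]1(C)CCc2c(C)c(O[Si](C)(C)C(C)(C)C)c(C)c(C)c2O1 | intermediate
15 | dimethyl[(1E,5E)-2,6,10-trimethylundeca-1,5,9-trien-1-yl]alumane | C[Al](C)/C=C(\C)CC/C=C(\C)CCC=C(C)C | intermediate
16 | chloro[(1E,5E)-2,6,10-trimethylundeca-1,5,9-trien-1-yl]zinc | Cl[Zn]/C=C(\C)CC/C=C(\C)CCC=C(C)C | intermediate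
17 | tert-butyldimethyl{[(2R)-2,5,7,8-tetramethyl-2-[(3E,7E)-4,8,12-trimethyltrideca-3,7,11-trien-1-yl]-3,4-dihydro-2H-chromen-6-yl]oxy}silane | CC(C)=CCC/C(C)=C/CC/C(C)=C/CC[C@]1(C)CCc2c(C)c(O[Si](C)(C)C(C)(C)C)c(C)c(C)c2O1 | intermediate
18 | (2R)-2,5,7,8-tetramethyl-2-[(3E,7E)-4,8,12-trimethyltrideca-3,7,11-trien-1-yl]-3,4-dihydro-2H-chromen-6-ol | CC(C)=CCC/C(C)=C/CC/C(C)=C/CC[C@]1(C)CCc2c(C)c(O)c(C)c(C)c2O1 | target

**Step count and risks**

Total step count: 10. Longest linear sequence: 8 steps (steps 3 to 10, from (S)-Trolox); the alkyne branch contributes steps 1 and 2.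

Steps most likely to fail:

Step 9. The alkylpalladium formed from 14 may undergo β-hydride elimination back to the vinyl compound, methyl instead of alkenyl transfer may occur, or the aluminium-to-zinc exchange may be sluggish in the presence of zirconium residues. The fallback reverses the polarity at the same bond (B-alkyl Suzuki–Miyaura coupling) and sets out from 11 and 5. Alkyne 5 is methylaluminated as in step 9 to alane 15, and the C–Al bond is cleaved with I2 (THF, −30 °C) to give (1E,5E)-1-iodo-2,6,10-trimethylundeca-1,5,9-triene F1. Alkene 11 is hydroborated with 9-BBN-H to borane 12, which is coupled directly with F1 [Pd(dppf)Cl2, AsPh3, Cs2CO3, DMF/THF/H2O, rt]. This should give 17, where the route is rejoined before step 10; steps 7 and 8 then fall away.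

Step 1. Regiocontrol may be lost, through allenyl instead of propargyl attack of 3 or SN2' attack on the allylic bromide, giving isomers that are hard to separate. The fallback builds the alkyne from a methyl ketone and sets out from 1. Alkylation of ethyl acetoacetate with 1 (NaOEt, EtOH) should give ethyl (4E)-2-acetyl-5,9-dimethyldeca-4,8-dienoate F3 (racemic at C2, which is lost in the next operation). Saponification and decarboxylation (aq NaOH, then H3O+, heat) give (5E)-6,10-dimethylundeca-5,9-dien-2-one F4. Kinetic enolisation with LiN(i-Pr)2 (THF, −78 °C) and trapping with ClP(O)(OEt)2 give diethyl (5E)-6,10-dimethylundeca-1,5,9-trien-2-yl phosphate F5. Further LiN(i-Pr)2 then eliminates F5 to alkyne 5, where the route is rejoined; step 2 is not needed.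

Step 5. Reduction may run past the aldehyde oxidation level if hemiacetal 9 collapses before the quench, or conversion of the hindered ester may be incomplete. The fallback reduces fully and re-oxidises, setting out from 8. LiAlH4 (THF, 0 °C) should give [(2S)-6-{[tert-butyl(dimethyl)silyl]oxy}-2,5,7,8-tetramethyl-3,4-dihydro-2H-chromen-2-yl]methanol F2. Swern oxidation [(COCl)2, DMSO, Et3N, CH2Cl2, −78 °C] then returns aldehyde 10.

**Further compounds**

F1 | step 9 | (1E,5E)-1-iodo-2,6,10-trimethylundeca-1,5,9-triene | I/C=C(\C)CC/C=C(\C)CCC=C(C)C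
F2 | step 5 | [(2S)-6-{[tert-butyl(dimethyl)silyl]oxy}-2,5,7,8-tetramethyl-3,4-dihydro-2H-chromen-2-yl]methanol | OC[C@]1(C)CCc2c(C)c(O[Si](C)(C)C(C)(C)C)c(C)c(C)c2O1
F3 | step 1 | ethyl (4E)-2-acetyl-5,9-dimethyldeca-4,8-dienoate (racemic) | CCOC(=O)C(C/C=C(\C)CCC=C(C)C)C(C)=O
F4 | step 1 | (5E)-6,10-dimethylundeca-5,9-dien-2-one | CC(=O)CC/C=C(\C)CCC=C(C)C
F5 | step 1 | diethyl (5E)-6,10-dimethylundeca-1,5,9-trien-2-yl phosphate | C=C(CC/C=C(\C)CCC=C(C)C)OP(=O)(OCC)OCC
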